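**Plan**

- Retrosynthetic cuts: the two Si–O bonds; the epoxide C–O bonds (back to the 1(10)E olefin); the C8 O–acyl bond (alcohol 20 + side-chain acid 33, itself cut at its CH2–O ester bond into two Baylis–Hillman units); C11=C13 and the O6–C12 lactone bond; then C7–C11 and C8–C9 in one operation (back to cyclohexenol 10); finally C6–C7 (enone 4 + Z-alkoxyvinyllithium 9).
- Enabling feature: C8–C9 lies between the C1=C10 olefin (the epoxide precursor) and the oxygen-bearing C6, so C9=C10–C1–C6(O−)–C7=C8 is a 3-oxido-1,5-diene. The ten-membered ring C1–C10 is therefore a six-membered ring (C1–C6, whose cis double bond is the 4Z olefin) enlarged by four carbons.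
- Forward order: carvone-derived cyclohexene, then the ten-membered ring by ring expansion with C7 alkylation in the same flask, then the γ-lactone, the α-methylene group, the side chain, and the epoxide ring last.
- Stereochemistry: C3 from (S)-carvone by Luche reduction; the carvone stereocentre (germacrane C1) steers the vinyl addition and is then consumed, relaying chirality to C8 through the chair; C7 by enolate alkylation; C6 by C8–OH-directed reduction; C1/C10 by peripheral epoxidation of the E olefin; side-chain olefins by allylic transposition of Baylis–Hillman adducts.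

Key step: step 7

Remark: ring compounds are described with germacrane numbering (ring C1–C10, lactone carbons C11–C13, C14 on C10, C15 on C4); the epoxide configuration is assumed to arise from peracid attack on the outer face of the E olefin, as is usual for germacranolides.

**Route**

Step 1
Reactants: 1 (S)-(+)-carvone
Product: 2 (1S,5S)-cis-carveol
Conditions: NaBH4, CeCl3·7H2O, MeOH, 0 °C
Reagents that add atoms: none
Why: Luche reduction gives clean 1,2-reduction, and axial hydride delivery to the half-chair with equatorial isopropenyl should give the alcohol cis to the isopropenyl group, which becomes C3 (S).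

Step 2
Reactants: 2 (1S,5S)-cis-carveol
Product: 3 tert-butyl{[(1S,5S)-2-methyl-5-(prop-1-en-2-yl)cyclohex-2-en-1-yl]oxy}dimethylsilane
Conditions: TBSCl, imidazole, DMF, rt
Reagents that add atoms: tert-butyldimethylsilyl chloride, CC(C)(C)[Si](C)(C)Cl
Why: Standard silylation of a secondary allylic alcohol; the TBS ether is chosen to survive organolithium, amide base, DDQ, borohydride and peracid steps.

Step 3
Reactants: 3 tert-butyl{[(1S,5S)-2-methyl-5-(prop-1-en-2-yl)cyclohex-2-en-1-yl]oxy}dimethylsilane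
Product: 4 (4S,6S)-4-[(tert-butyldimethylsilyl)oxy]-3-methyl-6-(prop-1-en-2-yl)cyclohex-2-en-1-one (silyloxy and isopropenyl cis)
Conditions: CrO3, 3,5-dimethylpyrazole, CH2Cl2, −20 °C
Reagents that add atoms: chromium trioxide, O=[Cr](=O)=O
Why: Chromium-mediated allylic oxidation should convert the only free ring CH2 allylic to the trisubstituted olefin into the enone under non-basic conditions, so the now α-carbonyl isopropenyl centre is not epimerised and no stereocentre is touched.

Step 4
Reactants: 5 4-methoxybenzyl alcohol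
Product: 6 4-methoxybenzyl vinyl ether
Conditions: Pd(OCOCF3)2 (cat.), 4,7-diphenyl-1,10-phenanthroline, Et3N, butyl vinyl ether (solvent), 75 °C
Reagents that add atoms: butyl vinyl ether, C=COCCCC
Why: Palladium-catalysed transfer vinylation (transetherification) of a primary alcohol, driven by the excess of butyl vinyl ether.

Step 5
Reactants: 6 4-methoxybenzyl vinyl ether
Product: 8 1-{[(Z)-2-bromoethenyl]oxymethyl}-4-methoxybenzene, via dibromo ether 7 (not isolated)
Conditions: Br2, CH2Cl2, −78 °C; then i-Pr2NEt, −78 °C → 40 °C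
Reagents that add atoms: bromine, BrBr
Why: Bromine addition to the vinyl ether followed by amine-induced loss of HBr through the α-bromo ether should give mainly the Z 2-bromovinyl ether (cis effect of 1-alkoxy-2-haloethenes), as for the ethyl analogue; the E isomer is removed by chromatography.

Step 6
Reactants: 8 1-{[(Z)-2-bromoethenyl]oxymethyl}-4-methoxybenzene; 4 (4S,6S)-4-[(tert-butyldimethylsilyl)oxy]-3-methyl-6-(prop-1-en-2-yl)cyclohex-2-en-1-one
Product: 10 (1S,4S,6S)-4-[(tert-butyldimethylsilyl)oxy]-1-[(Z)-2-(4-methoxybenzyloxy)ethenyl]-3-methyl-6-(prop-1-en-2-yl)cyclohex-2-en-1-ol, via vinyllithium 9 (not isolated)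
Conditions: t-BuLi (2 equiv), Et2O, −78 °C; then 4, THF, −78 °C
Reagents that add atoms: none
Why: Bromine–lithium exchange with retention gives the Z reagent, held by internal O–Li coordination, and its 1,2-addition to the enone from the face opposite the isopropenyl and silyloxy groups should set the carbinol centre with the two alkenyl groups trans.

Step 7
Reactants: 10 (1S,4S,6S)-4-[(tert-butyldimethylsilyl)oxy]-1-[(Z)-2-(4-methoxybenzyloxy)ethenyl]-3-methyl-6-(prop-1-en-2-yl)cyclohex-2-en-1-ol; 11 methyl bromoacetate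
Product: 14 methyl (3S,7R,8R)-3-[(tert-butyldimethylsilyl)oxy]-8-[(4-methoxybenzyl)oxy]-6-oxo-13-norgermacra-1(10)E,4Z-dien-12-oate, via potassium alkoxide 12 (not isolated), via potassium enolate 13 (not isolated)
Conditions: KN(SiMe3)2, THF, 0 → 45 °C; then 11, −78 → −40 °C
Reagents that add atoms: none
Why: Deprotonation gives alkoxide 12, whose C1–C6 σ-bond lies between the isopropenyl group (C9=C10) and the Z-alkoxyvinyl group (C7=C8), so a concerted [3,3]-sigmatropic shift through a chair transition state breaks C1–C6, makes C8–C9 and gives the cross-conjugated enolate 13, which methyl bromoacetate alkylates on C7. The closest known reaction type is the anionic oxy-Cope ring expansion of trans-1,2-dialkenylcyclohexenols to cyclodecadienones with alkylation of the enolate in the same flask. The ten-membered ring closes by a four-carbon ring expansion (a suprafacial six-centre shift, not an exo or endo cyclisation); the cyclohexene double bond survives as the 4Z olefin and the equatorial C1–C2 bond of the chair fixes the 1(10)E olefin. C8 (R) follows from chirality transfer, because the diequatorial alkenyl groups allow only one chair and the Z enol ether places the PMB-oxy group axial on C8, bridged to the alkoxide oxygen by K+. C7 (R) is set in the alkylation, the electrophile entering the outer face of the K+-chelated O6–C6=C7–C8–O8 enolate, anti to the new C8–C9 ring bond. The step needs chair over boat and C-alkylation over β-loss of the C8 alkoxy group; the diequatorial arrangement should secure the first, and the chelate, which holds the C8–O bond in the nodal plane of the enolate, the second.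

Step 8
Reactants: 14 methyl (3S,7R,8R)-3-[(tert-butyldimethylsilyl)oxy]-8-[(4-methoxybenzyl)oxy]-6-oxo-13-norgermacra-1(10)E,4Z-dien-12-oate
Product: 15 methyl (3S,7R,8R)-3-[(tert-butyldimethylsilyl)oxy]-8-hydroxy-6-oxo-13-norgermacra-1(10)E,4Z-dien-12-oate
Conditions: DDQ, CH2Cl2/pH 7 buffer (10:1), 0 °C; used at once
Reagents that add atoms: none
Why: Oxidative PMB cleavage (hydride abstraction by DDQ, hydrolysis of the oxocarbenium ion) under neutral conditions should spare the silyl ether, ester, enone and olefins and avoid retro-aldol opening of the β-hydroxy ketone.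

Step 9
Reactants: 15 methyl (3S,7R,8R)-3-[(tert-butyldimethylsilyl)oxy]-8-hydroxy-6-oxo-13-norgermacra-1(10)E,4Z-dien-12-oate
Product: 17 (3S,6R,7R,8R)-3-[(tert-butyldimethylsilyl)oxy]-8-hydroxy-13-norgermacra-1(10)E,4Z-dien-12,6-olide, via diol ester 16 (not isolated)
Conditions: Me4NBH(OAc)3, MeCN/AcOH (1:1), −30 °C; then PPTS, benzene, 50 °C
Reagents that add atoms: none
Why: Evans–Saksena reduction delivers hydride internally from boron bound to the C8 hydroxyl and should set C6 (R) anti to C8, after which equilibrating acid lactonisation is expected to close onto the allylic C6 oxygen to give the trans-fused 6,12-olide typical of 8β-hydroxy germacranolides.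

Step 10
Reactants: 17 (3S,6R,7R,8R)-3-[(tert-butyldimethylsilyl)oxy]-8-hydroxy-13-norgermacra-1(10)E,4Z-dien-12,6-olide
Product: 20 (3S,6R,7R,8R)-3-[(tert-butyldimethylsilyl)oxy]-8-hydroxygermacra-1(10)E,4Z,11(13)-trien-12,6-olide, via Mannich base 18 (not isolated), via methiodide 19 (not isolated)
Conditions: LiN(i-Pr)2 (3 equiv), THF, −78 °C; CH2=NMe2+ I−, −78 → 0 °C; MeI, MeOH, rt; NaHCO3 (aq), CH2Cl2
Reagents that add atoms: Eschenmoser's salt (N,N-dimethylmethyleneiminium iodide), C=[N+](C)C.[I-]
Why: Eschenmoser methylenation: Mannich reaction of the lithium lactone enolate (the C8 alkoxide is carried as a spectator), N-methylation and β-elimination of trimethylamine give the exocyclic C11=C13 olefin, C11 being the only enolisable position.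

Step 11
Reactants: 21 tert-butyl acrylate; 22 acetaldehyde
Product: 23 tert-butyl 3-hydroxy-2-methylidenebutanoate (racemic)
Conditions: DABCO (1 equiv), 1,4-dioxane/H2O (1:1), rt
Reagents that add atoms: none
Why: Baylis–Hillman reaction; the carbinol centre is removed in the next step, so the racemate is sufficient.

Step 12
Reactants: 23 tert-butyl 3-hydroxy-2-methylidenebutanoate
Product: 24 tert-butyl (2Z)-2-(bromomethyl)but-2-enoate
Conditions: NBS, Me2S, CH2Cl2, 0 °C → rt
Reagents that add atoms: N-bromosuccinimide, O=C1CCC(=O)N1Br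
Why: Bromide attacks the alkoxysulfonium derivative with allylic transposition (SN2'), which should give the trisubstituted olefin with the methyl group cis to CH2Br and trans to the ester, as is usual for Baylis–Hillman adducts.

Step 13
Reactants: 21 tert-butyl acrylate; 25 [(tert-butyldimethylsilyl)oxy]acetaldehyde
Product: 26 tert-butyl 4-[(tert-butyldimethylsilyl)oxy]-3-hydroxy-2-methylidenebutanoate (racemic)
Conditions: DABCO (1 equiv), 1,4-dioxane/H2O (1:1), rt
Reagents that add atoms: none
Why: Baylis–Hillman reaction of a reactive α-silyloxy aldehyde; the carbinol centre is removed in the next step.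

Step 14
Reactants: 26 tert-butyl 4-[(tert-butyldimethylsilyl)oxy]-3-hydroxy-2-methylidenebutanoate
Product: 28 tert-butyl (2E)-2-(acetoxymethyl)-4-[(tert-butyldimethylsilyl)oxy]but-2-enoate, via secondary acetate 27 (not isolated)
Conditions: Ac2O, Et3N, DMAP (cat.), CH2Cl2, 0 °C; then DABCO, THF, 65 °C
Reagents that add atoms: acetic anhydride, CC(=O)OC(C)=O
Why: Acetylation followed by DABCO-mediated 1,3-transposition of the Baylis–Hillman acetate (SN2' then SN2') should give the thermodynamic primary acetate with CH2OTBS trans to the ester.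

Step 15
Reactants: 28 tert-butyl (2E)-2-(acetoxymethyl)-4-[(tert-butyldimethylsilyl)oxy]but-2-enoate
Product: 30 (2E)-2-(acetoxymethyl)-4-[(tert-butyldimethylsilyl)oxy]but-2-enoic acid, via trimethylsilyl ester 29 (not isolated)
Conditions: TMSOTf, 2,6-lutidine, CH2Cl2, 0 °C → rt; then pH 4 buffer
Reagents that add atoms: none
Why: Silyl triflate-mediated cleavage of the tert-butyl ester (loss of isobutene, then hydrolysis of the silyl ester) should spare the TBS ether and the allylic acetate, which aqueous acid or base would not.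

Step 16
Reactants: 30 (2E)-2-(acetoxymethyl)-4-[(tert-butyldimethylsilyl)oxy]but-2-enoic acid; 24 tert-butyl (2Z)-2-(bromomethyl)but-2-enoate
Product: 31 tert-butyl (2E)-2-({[(2E)-2-(acetoxymethyl)-4-[(tert-butyldimethylsilyl)oxy]but-2-enoyl]oxy}methyl)but-2-enoate
Conditions: Cs2CO3, DMF, 0 °C → rt
Reagents that add atoms: none
Why: Direct SN2 displacement of the primary allylic bromide by the caesium carboxylate, a soft nucleophile that should attack the CH2 carbon and keep the conjugated trisubstituted olefin.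

Step 17
Reactants: 31 tert-butyl (2E)-2-({[(2E)-2-(acetoxymethyl)-4-[(tert-butyldimethylsilyl)oxy]but-2-enoyl]oxy}methyl)but-2-enoate
Product: 33 (2E)-2-({[(2E)-2-(acetoxymethyl)-4-[(tert-butyldimethylsilyl)oxy]but-2-enoyl]oxy}methyl)but-2-enoic acid, via trimethylsilyl ester 32 (not isolated)
Conditions: TMSOTf, 2,6-lutidine, CH2Cl2, 0 °C → rt; then pH 4 buffer
Reagents that add atoms: none
Why: The same silyl triflate cleavage removes the tert-butyl ester without touching the acetate, the inner ester link or the silyl ether.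

Step 18
Reactants: 20 (3S,6R,7R,8R)-3-[(tert-butyldimethylsilyl)oxy]-8-hydroxygermacra-1(10)E,4Z,11(13)-trien-12,6-olide; 33 (2E)-2-({[(2E)-2-(acetoxymethyl)-4-[(tert-butyldimethylsilyl)oxy]but-2-enoyl]oxy}methyl)but-2-enoic acid
Product: 35 8-O-acyl derivative of 20 (3,4'-bis-TBS ether of 1,10-deoxy target), via mixed anhydride 34 (not isolated)
Conditions: 2,4,6-Cl3C6H2COCl, Et3N, THF, rt; then 20, DMAP, toluene, rt
Reagents that add atoms: none
Why: Yamaguchi esterification acylates the hindered secondary C8 hydroxyl (the only free OH) with retention at C8 and without the basic conditions that would threaten the α-methylene lactone.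

Step 19
Reactants: 35 8-O-acyl derivative of 20
Product: 36 (1R,10R)-1,10-epoxide of 35
Conditions: mCPBA, NaHCO3, CH2Cl2, 0 °C
Reagents that add atoms: meta-chloroperoxybenzoic acid, OOC(=O)c1cccc(Cl)c1
Why: Prilezhaev epoxidation: the 1(10) olefin is the only double bond that is neither conjugated to a carbonyl nor flanked by two allylic oxygens, and attack on its outer face in the crossed ring conformation should give the trans 1R,10R epoxide from the E olefin.

Step 20
Reactants: 36 (1R,10R)-1,10-epoxide of 35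
Product: 37 target CNP0193678.1
Conditions: HF·pyridine, pyridine, THF, 0 °C → rt
Reagents that add atoms: none
Why: Buffered fluoride cleavage of both Si–O bonds, under conditions that a trisubstituted epoxide, the allylic acetate and the α-methylene lactone should tolerate.

**Compound list**

1 | (S)-(+)-carvone, (5S)-2-methyl-5-(prop-1-en-2-yl)cyclohex-2-en-1-one | CC1=CC[C@@H](CC1=O)C(C)=C | starting material
2 | (1S,5S)-cis-carveol | CC1=CC[C@@H](C[C@@H]1O)C(C)=C | intermediate
3 | tert-butyl{[(1S,5S)-2-methyl-5-(prop-1-en-2-yl)cyclohex-2-en-1-yl]oxy}dimethylsilane | CC1=CC[C@@H](C[C@@H]1O[Si](C)(C)C(C)(C)C)C(C)=C | intermediate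
4 | (4S,6S)-4-[(tert-butyldimethylsilyl)oxy]-3-methyl-6-(prop-1-en-2-yl)cyclohex-2-en-1-one | CC1=CC(=O)[C@@H](C[C@@H]1O[Si](C)(C)C(C)(C)C)C(C)=C | intermediate
5 | 4-methoxybenzyl alcohol | COc1ccc(CO)cc1 | starting material
6 | 4-methoxybenzyl vinyl ether | COc1ccc(COC=C)cc1 | intermediate
7 | 1-[(1,2-dibromoethoxy)methyl]-4-methoxybenzene (racemic) | COc1ccc(COC(Br)CBr)cc1 | intermediate (not isolated)
8 | 1-{[(Z)-2-bromoethenyl]oxymethyl}-4-methoxybenzene | COc1ccc(CO/C=C\Br)cc1 | intermediate
9 | [(Z)-2-(4-methoxybenzyloxy)ethenyl]lithium | COc1ccc(CO/C=C\[Li])cc1 | intermediate (not isolated)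
10 | (1S,4S,6S)-4-[(tert-butyldimethylsilyl)oxy]-1-[(Z)-2-(4-methoxybenzyloxy)ethenyl]-3-methyl-6-(prop-1-en-2-yl)cyclohex-2-en-1-ol | CC1=C[C@@](O)(/C=C\OCc2ccc(OC)cc2)[C@@H](C[C@@H]1O[Si](C)(C)C(C)(C)C)C(C)=C | intermediate
11 | methyl bromoacetate | COC(=O)CBr | starting material
12 | potassium alkoxide of 10 | [K+].CC1=C[C@@]([O-])(/C=C\OCc2ccc(OC)cc2)[C@@H](C[C@@H]1O[Si](C)(C)C(C)(C)C)C(C)=C | intermediate (not isolated)
13 | potassium (3S,8R)-3-[(tert-butyldimethylsilyl)oxy]-8-[(4-methoxybenzyl)oxy]-11,12,13-trinorgermacra-1(10)E,4Z,6-trien-6-olate (O6 cis to C8, C5 trans to C8 across C6=C7) | [K+].C1/C(C)=C/C[C@H](O[Si](C)(C)C(C)(C)C)/C(C)=C\C(\[O-])=C\[C@@H]1OCc2ccc(OC)cc2 | intermediate (not isolated)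
14 | methyl (3S,7R,8R)-3-[(tert-butyldimethylsilyl)oxy]-8-[(4-methoxybenzyl)oxy]-6-oxo-13-norgermacra-1(10)E,4Z-dien-12-oate | O=C1/C=C(/C)[C@@H](O[Si](C)(C)C(C)(C)C)C/C=C(\C)C[C@@H](OCc2ccc(OC)cc2)[C@H]1CC(=O)OC | intermediate
15 | methyl (3S,7R,8R)-3-[(tert-butyldimethylsilyl)oxy]-8-hydroxy-6-oxo-13-norgermacra-1(10)E,4Z-dien-12-oate | O=C1/C=C(/C)[C@@H](O[Si](C)(C)C(C)(C)C)C/C=C(\C)C[C@@H](O)[C@H]1CC(=O)OC | intermediate
16 | methyl (3S,6R,7R,8R)-3-[(tert-butyldimethylsilyl)oxy]-6,8-dihydroxy-13-norgermacra-1(10)E,4Z-dien-12-oate | O[C@@H]1/C=C(/C)[C@@H](O[Si](C)(C)C(C)(C)C)C/C=C(\C)C[C@@H](O)[C@H]1CC(=O)OC | intermediate (not isolated)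
17 | (3S,6R,7R,8R)-3-[(tert-butyldimethylsilyl)oxy]-8-hydroxy-13-norgermacra-1(10)E,4Z-dien-12,6-olide (trans-fused) | C1C(=O)O[C@@H]2/C=C(/C)[C@@H](O[Si](C)(C)C(C)(C)C)C/C=C(\C)C[C@@H](O)[C@@H]12 | intermediate
18 | 13-(dimethylamino)-11,13-dihydro derivative of 20 (C11 configuration not defined, lost on elimination) | CN(C)CC1C(=O)O[C@@H]2/C=C(/C)[C@@H](O[Si](C)(C)C(C)(C)C)C/C=C(\C)C[C@@H](O)[C@@H]12 | intermediate (not isolated)
19 | trimethylammonium iodide from 18 | C[N+](C)(C)CC1C(=O)O[C@@H]2/C=C(/C)[C@@H](O[Si](C)(C)C(C)(C)C)C/C=C(\C)C[C@@H](O)[C@@H]12.[I-] | intermediate (not isolated)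
20 | (3S,6R,7R,8R)-3-[(tert-butyldimethylsilyl)oxy]-8-hydroxygermacra-1(10)E,4Z,11(13)-trien-12,6-olide | C=C1C(=O)O[C@@H]2/C=C(/C)[C@@H](O[Si](C)(C)C(C)(C)C)C/C=C(\C)C[C@@H](O)[C@@H]12 | intermediate
21 | tert-butyl acrylate | C=CC(=O)OC(C)(C)C | starting material
22 | acetaldehyde | CC=O | starting material
23 | tert-butyl 3-hydroxy-2-methylidenebutanoate (racemic) | CC(O)C(=C)C(=O)OC(C)(C)C | intermediate
24 | tert-butyl (2Z)-2-(bromomethyl)but-2-enoate | C/C=C(\CBr)C(=O)OC(C)(C)C | intermediate
25 | [(tert-butyldimethylsilyl)oxy]acetaldehyde | O=CCO[Si](C)(C)C(C)(C)C | starting material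
26 | tert-butyl 4-[(tert-butyldimethylsilyl)oxy]-3-hydroxy-2-methylidenebutanoate (racemic) | C=C(C(O)CO[Si](C)(C)C(C)(C)C)C(=O)OC(C)(C)C | intermediate
27 | tert-butyl 3-acetoxy-4-[(tert-butyldimethylsilyl)oxy]-2-methylidenebutanoate (racemic) | C=C(C(OC(C)=O)CO[Si](C)(C)C(C)(C)C)C(=O)OC(C)(C)C | intermediate (not isolated)
28 | tert-butyl (2E)-2-(acetoxymethyl)-4-[(tert-butyldimethylsilyl)oxy]but-2-enoate | CC(=O)OC/C(=C\CO[Si](C)(C)C(C)(C)C)C(=O)OC(C)(C)C | intermediate
29 | trimethylsilyl (2E)-2-(acetoxymethyl)-4-[(tert-butyldimethylsilyl)oxy]but-2-enoate | CC(=O)OC/C(=C\CO[Si](C)(C)C(C)(C)C)C(=O)O[Si](C)(C)C | intermediate (not isolated)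
30 | (2E)-2-(acetoxymethyl)-4-[(tert-butyldimethylsilyl)oxy]but-2-enoic acid | CC(=O)OC/C(=C\CO[Si](C)(C)C(C)(C)C)C(=O)O | intermediate
31 | tert-butyl (2E)-2-({[(2E)-2-(acetoxymethyl)-4-[(tert-butyldimethylsilyl)oxy]but-2-enoyl]oxy}methyl)but-2-enoate | C/C=C(\COC(=O)/C(=C/CO[Si](C)(C)C(C)(C)C)COC(C)=O)C(=O)OC(C)(C)C | intermediate
32 | trimethylsilyl ester of 33 | C/C=C(\COC(=O)/C(=C/CO[Si](C)(C)C(C)(C)C)COC(C)=O)C(=O)O[Si](C)(C)C | intermediate (not isolated)
33 | (2E)-2-({[(2E)-2-(acetoxymethyl)-4-[(tert-butyldimethylsilyl)oxy]but-2-enoyl]oxy}methyl)but-2-enoic acid | C/C=C(\COC(=O)/C(=C/CO[Si](C)(C)C(C)(C)C)COC(C)=O)C(=O)O | intermediate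
34 | mixed anhydride of 33 with 2,4,6-trichlorobenzoic acid | C/C=C(\COC(=O)/C(=C/CO[Si](C)(C)C(C)(C)C)COC(C)=O)C(=O)OC(=O)c1c(Cl)cc(Cl)cc1Cl | intermediate (not isolated)
35 | (3S,6R,7R,8R)-3-[(tert-butyldimethylsilyl)oxy]-8-[(acyl 33)oxy]germacra-1(10)E,4Z,11(13)-trien-12,6-olide | C=C1C(=O)O[C@@H]2/C=C(/C)[C@@H](O[Si](C)(C)C(C)(C)C)C/C=C(\C)C[C@@H](OC(=O)/C(=C/C)COC(=O)/C(=C/CO[Si](C)(C)C(C)(C)C)COC(C)=O)[C@@H]12 | intermediate
36 | (1R,10R)-1,10-epoxide of 35 (3,4'-bis-TBS ether of the target) | C=C1C(=O)O[C@@H]2/C=C(/C)[C@@H](O[Si](C)(C)C(C)(C)C)C[C@H]3O[C@]3(C)C[C@@H](OC(=O)/C(=C/C)COC(=O)/C(=C/CO[Si](C)(C)C(C)(C)C)COC(C)=O)[C@@H]12 | intermediate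
37 | CNP0193678.1, (1R,3S,6R,7R,8R,10R)-1,10-epoxy-3-hydroxy-8-acyloxygermacra-4Z,11(13)-dien-12,6-olide with the bis-enoate side chain | C=C1C(=O)O[C@@H]2/C=C(/C)[C@@H](O)C[C@H]3O[C@]3(C)C[C@@H](OC(=O)/C(=C/C)COC(=O)/C(=C/CO)COC(C)=O)[C@@H]12 | target

**Step count**

Total: 20 steps. Longest linear sequence: 11 steps (1, 2, 3, 6, 7, 8, 9, 10, 18, 19, 20).

**Three steps most likely to fail**

Step 7. What may go wrong: leakage through a boat transition state (loss of C8 control), β-elimination of the C8 alkoxy group from the warm potassium enolate, or poor facial selectivity in the C7 alkylation. Fallback, from 10 back to 14: the rearrangement is run with KN(SiMe3)2 in THF only until 10 is consumed and the enolate is quenched on oxygen with Me3SiCl/Et3N at −78 °C, giving the trimethylsilyl enol ether F1, which is isolated. MeLi in THF at 0 °C then regenerates a lithium enolate, which holds the O6/O8 chelate more tightly and is never heated, and methyl bromoacetate 11 at −78 °C should give 14.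

Step 9. What may go wrong: the free C8 hydroxyl competes for the ester (closure to the 8,12-olide before or after the reduction), so that hydride direction or ring-closure regiochemistry is lost. Fallback, from 14 (C8 oxygen still protected) back to 20: LiBH(s-Bu)3 in THF at −78 °C should attack the ketone from the outer face, and the alkoxide closes to the cis-fused 6-epi lactone F2. LiOH in THF/H2O opens it to the 6S hydroxy acid F3, which is used at once. Mitsunobu lactonisation (PPh3, DIAD, toluene, 0 °C) inverts C6 and gives the trans-fused lactone F4. Eschenmoser methylenation as in step 10 gives the α-methylene lactone F5, and DDQ as in step 8 releases 20.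

Step 10. What may go wrong: translactonisation towards O8 or incomplete enolisation in the alkoxide-bearing dianion. Fallback, from 17 back to 20: Et3SiCl/imidazole in DMF gives the triethylsilyl ether F6. The methylenation sequence of step 10 with one enolate only (LiN(i-Pr)2, Eschenmoser's salt, MeI, NaHCO3) gives the α-methylene lactone triethylsilyl ether F7. Brief HF·pyridine/pyridine in THF at 0 °C should remove the secondary TES ether well before the hindered TBS ether and return 20.

**Further compounds**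

F1 | step 7 | trimethylsilyl enol ether of the ring-expanded ketone (C6–OSiMe3, C6=C7, 3S, 8R) | C1/C(C)=C/C[C@H](O[Si](C)(C)C(C)(C)C)/C(C)=C\C(\O[Si](C)(C)C)=C\[C@@H]1OCc2ccc(OC)cc2
F2 | step 9 | (3S,6S,7R,8R)-3-[(tert-butyldimethylsilyl)oxy]-8-[(4-methoxybenzyl)oxy]-13-norgermacra-1(10)E,4Z-dien-12,6-olide (cis-fused, 6-epi) | C1C(=O)O[C@H]2/C=C(/C)[C@@H](O[Si](C)(C)C(C)(C)C)C/C=C(\C)C[C@@H](OCc3ccc(OC)cc3)[C@@H]12
F3 | step 9 | (3S,6S,7S,8R)-3-[(tert-butyldimethylsilyl)oxy]-6-hydroxy-8-[(4-methoxybenzyl)oxy]-13-norgermacra-1(10)E,4Z-dien-12-oic acid | O[C@H]1/C=C(/C)[C@@H](O[Si](C)(C)C(C)(C)C)C/C=C(\C)C[C@@H](OCc2ccc(OC)cc2)[C@H]1CC(=O)O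
F4 | step 9 | (3S,6R,7R,8R)-3-[(tert-butyldimethylsilyl)oxy]-8-[(4-methoxybenzyl)oxy]-13-norgermacra-1(10)E,4Z-dien-12,6-olide (trans-fused) | C1C(=O)O[C@@H]2/C=C(/C)[C@@H](O[Si](C)(C)C(C)(C)C)C/C=C(\C)C[C@@H](OCc3ccc(OC)cc3)[C@@H]12
F5 | step 9 | (3S,6R,7R,8R)-3-[(tert-butyldimethylsilyl)oxy]-8-[(4-methoxybenzyl)oxy]germacra-1(10)E,4Z,11(13)-trien-12,6-olide | C=C1C(=O)O[C@@H]2/C=C(/C)[C@@H](O[Si](C)(C)C(C)(C)C)C/C=C(\C)C[C@@H](OCc3ccc(OC)cc3)[C@@H]12
F6 | step 10 | 8-O-triethylsilyl ether of 17 | C1C(=O)O[C@@H]2/C=C(/C)[C@@H](O[Si](C)(C)C(C)(C)C)C/C=C(\C)C[C@@H](O[Si](CC)(CC)CC)[C@@H]12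
F7 | step 10 | 8-O-triethylsilyl ether of 20 | C=C1C(=O)O[C@@H]2/C=C(/C)[C@@H](O[Si](C)(C)C(C)(C)C)C/C=C(\C)C[C@@H](O[Si](CC)(CC)CC)[C@@H]12
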